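**Retrosynthetic overview**
- The target is epigallocatechin-(4β→8)-epigallocatechin 3-O-gallate-(4β→8)-epigallocatechin. It is reached by hydrogenolysis of a perbenzylated trimer gallate, with the gallate placed on middle O3 after desilylation and the top C3–OH derived from a C3–B bond.
- Key disconnection: ring C of the top unit (O1, C2, C3, C4, C4a, C8a) is cut at O1–C2 and C3–C4. The feature that carries the strategy is the contiguous C2-aryl / C3-oxygen / C4-aryl triad (2,3-cis-3,4-trans) fused to the 5,7-dioxygenated ring A. It maps onto an ortho-quinone methide (O1=C8a–C4a=C4, with ring A of the middle unit on C4) plus a (Z)-β-borylstyrene.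
- The ortho-hydroxybenzhydrol comes from the C8 aryllithium of a bromine-capped middle–bottom dimer and an O-allyl salicylaldehyde. The dimer comes from Lewis acid coupling of a C4-activated 8-bromoflavan with a benzylated flavan (C4–C8 bond, 4β).
- Ring order: the bottom and middle flavan ring systems are taken intact from (−)-epigallocatechin, and top rings A and B are bought as benzaldehydes. Top ring C is the only ring built, in the key step.

Key step: step 13

Assumption: the enantiomer of the phosphoric acid that gives 19 is taken as the one matched to the stereocentres of the dimer (the sense of induction is not assigned in advance); the benzhydrols are drawn as one carbinol epimer, although both should form and both are carried on.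

**Route**

Step 1
Reactants: 1 (−)-epigallocatechin
Product: 2 5,7,3',4',5'-penta-O-benzyl-(−)-epigallocatechin (3-OH free)
Conditions: BnBr (5.5 equiv), K2CO3, DMF, 0 °C → rt, argon
Reagents that add atoms: benzyl bromide, BrCc1ccccc1
Why: Williamson etherification; K2CO3 ionises only the five phenols, so the secondary 3-OH stays free and C2/C3 are untouched.

Step 2
Reactants: 2 penta-O-benzyl-epigallocatechin
Product: 3 8-bromo-5,7,3',4',5'-penta-O-benzyl-epigallocatechin
Conditions: NBS (1.0 equiv), CH2Cl2, −78 °C → rt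
Reagents that add atoms: N-bromosuccinimide, O=C1CCC(=O)N1Br
Why: Electrophilic aromatic bromination goes to C8, the most nucleophilic position of the 5,7-dialkoxy ring A of benzylated flavan-3-ols, and installs both the later lithiation handle and a cap against self-condensation.

Step 3
Reactants: 3 8-bromo-penta-O-benzyl-epigallocatechin
Product: 4 8-bromo-3-O-(tert-butyldimethylsilyl)-penta-O-benzyl-epigallocatechin
Conditions: TBSOTf, 2,6-lutidine, CH2Cl2, 0 °C
Reagents that add atoms: tert-butyldimethylsilyl triflate, CC(C)(C)[Si](C)(C)OS(=O)(=O)C(F)(F)F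
Why: Silylation of the hindered axial secondary alcohol with a silyl triflate gives an O3 group that survives aryllithium chemistry and is orthogonal to benzyl.

Step 4
Reactants: 4 8-bromo-3-O-TBS-penta-O-benzyl-epigallocatechin
Product: 5 8-bromo-4β-(2-ethoxyethoxy)-3-O-TBS-penta-O-benzyl-epigallocatechin (2,3-cis-3,4-trans)
Conditions: DDQ (2 equiv), 2-ethoxyethanol (5 equiv), CH2Cl2, rt
Reagents that add atoms: 2-ethoxyethanol, CCOCCO
Why: DDQ benzylic oxidation (hydride abstraction from C4 gives the ring-A-stabilised flavan-4-yl cation), and the alcohol adds anti to the C3 silyloxy group to give the 4β ether; this centre is ionised again in step 6.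

Step 5
Reactants: 2 penta-O-benzyl-epigallocatechin
Product: 6 3,5,7,3',4',5'-hexa-O-benzyl-(−)-epigallocatechin
Conditions: NaH, BnBr, n-Bu4NI (cat.), DMF, 0 °C → rt
Reagents that add atoms: benzyl bromide, BrCc1ccccc1
Why: Williamson etherification of the 3-alkoxide protects bottom O3 against the later aryllithium; no stereocentre is touched.

Step 6
Reactants: 5 C4-activated 8-bromoflavan; 6 hexa-O-benzyl-epigallocatechin (2 equiv)
Product: 7 dimer bromide: 8-bromo-3-O-TBS-penta-O-benzyl-epigallocatechin-(4β→8)-hexa-O-benzyl-epigallocatechin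
Conditions: TMSOTf (0.2 equiv), CH2Cl2, −78 → −40 °C
Reagents that add atoms: none
Why: Lewis acid ionisation of the C4 ether gives a flavan-4-yl cation that undergoes Friedel–Crafts attack by C8 of 6 on the face opposite the C3 silyloxy and C2 aryl groups, so middle C4 is set 3,4-trans (4β); the bromine at C8 keeps the electrophile from adding to itself.

Step 7
Reactants: 8 2,4,6-trihydroxybenzaldehyde
Product: 9 2,4-bis(benzyloxy)-6-hydroxybenzaldehyde
Conditions: BnBr (2.1 equiv), K2CO3, DMF, rt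
Reagents that add atoms: benzyl bromide, BrCc1ccccc1
Why: Williamson etherification stops at the dibenzyl ether because the last ortho hydroxyl is held in a hydrogen bond to the formyl oxygen and is the least nucleophilic.

Step 8
Reactants: 9 2,4-bis(benzyloxy)-6-hydroxybenzaldehyde
Product: 10 2-allyloxy-4,6-bis(benzyloxy)benzaldehyde
Conditions: allyl bromide, K2CO3, DMF, 60 °C
Reagents that add atoms: allyl bromide, C=CCBr
Why: Williamson allylation under forcing conditions masks the chelated phenol with a group that is inert to aryllithiums and removable under neutral conditions.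

Step 9
Reactants: 7 dimer bromide; 10 2-allyloxy-4,6-bis(benzyloxy)benzaldehyde (1.5 equiv)
Product: 12 dimer C8 benzhydrol allyl ether (both carbinol epimers), via C8-lithio dimer 11 (not isolated)
Conditions: t-BuLi (2.05 equiv), THF, −78 °C; then 10, −78 → −20 °C; aq. NaHCO3
Reagents that add atoms: none
Why: Bromine–lithium exchange at C8 of the middle unit followed by 1,2-addition of the aryllithium to the aldehyde; the new carbinol centre is not controlled and need not be, since it is erased on ionisation in step 13.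

Step 10
Reactants: 12 benzhydrol allyl ether
Product: 13 ortho-hydroxybenzhydrol on C8 of the protected middle–bottom dimer (both carbinol epimers)
Conditions: Pd(PPh3)4 (5 mol %), morpholine (5 equiv), THF, rt
Reagents that add atoms: none
Why: Tsuji–Trost-type deallylation (π-allyl palladium formation from the aryl allyl ether, allyl transfer to morpholine) frees the phenol under neutral conditions that leave the acid-labile benzhydrol, the silyl ether and the benzyl ethers alone.

Step 11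
Reactants: 14 3,4,5-tris(benzyloxy)benzaldehyde
Product: 15 5-ethynyl-1,2,3-tris(benzyloxy)benzene
Conditions: dimethyl (1-diazo-2-oxopropyl)phosphonate, K2CO3, MeOH/THF, 0 °C → rt
Reagents that add atoms: dimethyl (1-diazo-2-oxopropyl)phosphonate, CC(=O)C(=[N+]=[N-])P(=O)(OC)OC
Why: Seyferth–Gilbert homologation in the Ohira–Bestmann form converts the non-enolisable aryl aldehyde into the terminal alkyne under mild base.

Step 12
Reactants: 15 arylacetylene (1.2 equiv); 16 pinacolborane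
Product: 17 (Z)-2-[3,4,5-tris(benzyloxy)phenyl]ethenyl pinacolboronate
Conditions: [Rh(cod)Cl]2 (1.5 mol %), P(i-Pr)3 (6 mol %), Et3N, cyclohexane, rt
Reagents that add atoms: none
Why: Rhodium-catalysed trans-hydroboration of a terminal alkyne through a rhodium vinylidene places boron and the aryl group cis, giving the Z alkenylboronate.

Step 13
Reactants: 13 ortho-hydroxybenzhydrol; 17 (Z)-styrylboronate (3 equiv)
Product: 19 protected trimer with a pinacolboryl group on top C3 (top unit 2,3-cis-3,4-trans), via ortho-quinone methide 18 (not isolated)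
Conditions: 3,3'-bis(2,4,6-triisopropylphenyl)-1,1'-binaphthyl-2,2'-diyl hydrogen phosphate (10 mol %, one enantiomer, chosen to give 19), 5 Å MS, CH2Cl2, −20 °C → rt
Reagents that add atoms: none
Why: Proposed new method: the phosphoric acid ionises either carbinol epimer of 13, with loss of water to the sieves, to the hydrogen-bonded ortho-quinone methide 18, and its 1-oxadiene O1=C8a–C4a=C4 takes up the alkene of 17 in an asynchronous inverse-demand hetero-Diels–Alder [4+2] in which the boron-bearing carbon bonds to C4 and O1 then closes on the benzylic carbon, whose developing positive charge is stabilised by ring B and by the adjacent C–B bond. The closest known reaction type is the chiral phosphoric acid catalysed [4+2] of ortho-quinone methides from ortho-hydroxybenzhydrols with styrenes; a β-borylstyrene and a methide carrying a flavan ring A are not covered by it. Ring C of the top unit is closed by the cycloaddition itself, with C3–C4 and O1–C2 formed on one face of the alkene. The C2/C3 cis relation is copied from the Z geometry of 17; the C3/C4 trans relation follows from the methide aryl lying syn to the carbonyl oxygen (the C5 benzyloxy group disfavours the other geometry through allylic strain) combined with endo placement of ring B and boron, which is also the approach that keeps the pinacolboryl group away from the methide aryl; the absolute sense is set by the phosphate bound to the quinone methide oxygen, the stereocentres of the dimer acting as a matched or mismatched bias. The step needs regioselectivity (secured by the benzylic and β-boron stabilisation that makes the boron-bearing carbon the nucleophilic end), ring closure in preference to loss of boron with alkenyl transfer (secured by the poorly ionising pinacol ester and the phenol oxygen held next to the cation) and attack by the alkene in preference to the free C6 positions of other flavan A rings (secured by their shielding between two benzyloxy groups and by the excess of 17).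

Step 14
Reactants: 19 C3-boryl trimer
Product: 20 protected trimer with free top 3-OH (middle 3-O-TBS)
Conditions: 30% H2O2, 2 M NaOH, THF, 0 °C → rt
Reagents that add atoms: hydrogen peroxide, OO
Why: Boronate oxidation (hydroperoxide ate complex, 1,2-shift of C3 from boron to oxygen) proceeds with retention, so the 2,3-cis-3,4-trans array is kept; the same oxidation is the known second half of the hydroboration route from flav-3-enes to flavan-3-ols.

Step 15
Reactants: 20 top 3-OH trimer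
Product: 21 top 3-O-benzyl trimer (middle 3-O-TBS)
Conditions: NaH, BnBr, n-Bu4NI (cat.), DMF, 0 °C → rt
Reagents that add atoms: benzyl bromide, BrCc1ccccc1
Why: Williamson etherification caps the top 3-OH so that only middle O3 is acylated later; the silyl ether is stable to the alkoxide and no stereocentre is involved.

Step 16
Reactants: 21 top 3-O-benzyl trimer silyl ether
Product: 22 perbenzylated trimer with free middle 3-OH
Conditions: TBAF, THF, rt → 40 °C
Reagents that add atoms: none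
Why: Fluoride desilylation frees the single hydroxyl of the molecule; the benzyl ethers and interflavan bonds are inert to fluoride.

Step 17
Reactants: 22 middle 3-OH trimer; 23 3,4,5-tris(benzyloxy)benzoyl chloride (3 equiv)
Product: 24 perbenzylated trimer 3-O-gallate (gallate on the middle unit)
Conditions: Et3N, DMAP (1 equiv), CH2Cl2, rt → 40 °C
Reagents that add atoms: none
Why: DMAP-mediated acylation of the only free (axial, hindered) alcohol through the acylpyridinium ion; esterification at oxygen leaves C3 unchanged.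

Step 18
Reactants: 24 perbenzylated trimer gallate
Product: 25 epigallocatechin-(4β→8)-epigallocatechin 3-O-gallate-(4β→8)-epigallocatechin (CNP0278699.1)
Conditions: H2 (1 atm), Pd(OH)2/C, THF/MeOH/H2O, rt
Reagents that add atoms: none
Why: Catalytic hydrogenolysis removes all twenty benzyl ethers under neutral conditions that should spare the ester, the C2–O1 bonds and the interflavan C4–C8 bonds.

**Compound list**

1 | (−)-epigallocatechin | O[C@@H]1Cc2c(O)cc(O)cc2O[C@@H]1c1cc(O)c(O)c(O)c1 | starting material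
2 | 5,7,3',4',5'-penta-O-benzyl-(−)-epigallocatechin | O[C@@H]1Cc2c(OCc3ccccc3)cc(OCc3ccccc3)cc2O[C@@H]1c1cc(OCc2ccccc2)c(OCc2ccccc2)c(OCc2ccccc2)c1 | intermediate
3 | 8-bromo-penta-O-benzyl-epigallocatechin | O[C@@H]1Cc2c(OCc3ccccc3)cc(OCc3ccccc3)c(Br)c2O[C@@H]1c1cc(OCc2ccccc2)c(OCc2ccccc2)c(OCc2ccccc2)c1 | intermediate
4 | 8-bromo-3-O-TBS-penta-O-benzyl-epigallocatechin | CC(C)(C)[Si](C)(C)O[C@@H]1Cc2c(OCc3ccccc3)cc(OCc3ccccc3)c(Br)c2O[C@@H]1c1cc(OCc2ccccc2)c(OCc2ccccc2)c(OCc2ccccc2)c1 | intermediate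
5 | 8-bromo-4β-(2-ethoxyethoxy)-3-O-TBS-penta-O-benzyl-epigallocatechin | CC(C)(C)[Si](C)(C)O[C@@H]1[C@@H](OCCOCC)c2c(OCc3ccccc3)cc(OCc3ccccc3)c(Br)c2O[C@@H]1c1cc(OCc2ccccc2)c(OCc2ccccc2)c(OCc2ccccc2)c1 | intermediate
6 | 3,5,7,3',4',5'-hexa-O-benzyl-(−)-epigallocatechin | c1ccccc1CO[C@@H]1Cc2c(OCc3ccccc3)cc(OCc3ccccc3)cc2O[C@@H]1c1cc(OCc2ccccc2)c(OCc2ccccc2)c(OCc2ccccc2)c1 | intermediate
7 | dimer bromide (middle unit 8-Br, 3-O-TBS, 4β→8 to the hexabenzyl bottom unit) | CC(C)(C)[Si](C)(C)O[C@@H]1[C@@H](c2c(OCc5ccccc5)cc(OCc5ccccc5)c3c2O[C@H](c2cc(OCc5ccccc5)c(OCc5ccccc5)c(OCc5ccccc5)c2)[C@H](OCc5ccccc5)C3)c2c(OCc5ccccc5)cc(OCc5ccccc5)c(Br)c2O[C@@H]1c1cc(OCc5ccccc5)c(OCc5ccccc5)c(OCc5ccccc5)c1 | intermediate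
8 | 2,4,6-trihydroxybenzaldehyde | O=Cc1c(O)cc(O)cc1O | starting material
9 | 2,4-bis(benzyloxy)-6-hydroxybenzaldehyde | O=Cc1c(O)cc(OCc2ccccc2)cc1OCc1ccccc1 | intermediate
10 | 2-allyloxy-4,6-bis(benzyloxy)benzaldehyde | C=CCOc1cc(OCc2ccccc2)cc(OCc2ccccc2)c1C=O | intermediate
11 | C8-lithio dimer | CC(C)(C)[Si](C)(C)O[C@@H]1[C@@H](c2c(OCc5ccccc5)cc(OCc5ccccc5)c3c2O[C@H](c2cc(OCc5ccccc5)c(OCc5ccccc5)c(OCc5ccccc5)c2)[C@H](OCc5ccccc5)C3)c2c(OCc5ccccc5)cc(OCc5ccccc5)c([Li])c2O[C@@H]1c1cc(OCc5ccccc5)c(OCc5ccccc5)c(OCc5ccccc5)c1 | intermediate (not isolated)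
12 | dimer C8 benzhydrol allyl ether (one carbinol epimer drawn) | CC(C)(C)[Si](C)(C)O[C@@H]1[C@@H](c2c(OCc5ccccc5)cc(OCc5ccccc5)c3c2O[C@H](c2cc(OCc5ccccc5)c(OCc5ccccc5)c(OCc5ccccc5)c2)[C@H](OCc5ccccc5)C3)c2c(OCc5ccccc5)cc(OCc5ccccc5)c([C@@H](O)c4c(OCC=C)cc(OCc5ccccc5)cc4OCc5ccccc5)c2O[C@@H]1c1cc(OCc5ccccc5)c(OCc5ccccc5)c(OCc5ccccc5)c1 | intermediate
13 | ortho-hydroxybenzhydrol on C8 of the dimer (one carbinol epimer drawn) | CC(C)(C)[Si](C)(C)O[C@@H]1[C@@H](c2c(OCc5ccccc5)cc(OCc5ccccc5)c3c2O[C@H](c2cc(OCc5ccccc5)c(OCc5ccccc5)c(OCc5ccccc5)c2)[C@H](OCc5ccccc5)C3)c2c(OCc5ccccc5)cc(OCc5ccccc5)c([C@@H](O)c4c(O)cc(OCc5ccccc5)cc4OCc5ccccc5)c2O[C@@H]1c1cc(OCc5ccccc5)c(OCc5ccccc5)c(OCc5ccccc5)c1 | intermediate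
14 | 3,4,5-tris(benzyloxy)benzaldehyde | O=Cc1cc(OCc2ccccc2)c(OCc2ccccc2)c(OCc2ccccc2)c1 | starting material
15 | 5-ethynyl-1,2,3-tris(benzyloxy)benzene | C#Cc1cc(OCc2ccccc2)c(OCc2ccccc2)c(OCc2ccccc2)c1 | intermediate
16 | pinacolborane | CC1(C)OBOC1(C)C | starting material
17 | (Z)-2-[3,4,5-tris(benzyloxy)phenyl]ethenyl pinacolboronate | CC1(C)OB(/C=C\c2cc(OCc3ccccc3)c(OCc3ccccc3)c(OCc3ccccc3)c2)OC1(C)C | intermediate
18 | ortho-quinone methide (methide aryl syn to the carbonyl oxygen) | CC(C)(C)[Si](C)(C)O[C@@H]1[C@@H](c2c(OCc5ccccc5)cc(OCc5ccccc5)c3c2O[C@H](c2cc(OCc5ccccc5)c(OCc5ccccc5)c(OCc5ccccc5)c2)[C@H](OCc5ccccc5)C3)c2c(OCc5ccccc5)cc(OCc5ccccc5)c(/C=C4\C(=O)C=C(OCc5ccccc5)C=C4OCc5ccccc5)c2O[C@@H]1c1cc(OCc5ccccc5)c(OCc5ccccc5)c(OCc5ccccc5)c1 | intermediate (not isolated)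
19 | protected trimer with pinacolboryl on top C3 | CC(C)(C)[Si](C)(C)O[C@@H]1[C@@H](c2c(OCc5ccccc5)cc(OCc5ccccc5)c3c2O[C@H](c2cc(OCc5ccccc5)c(OCc5ccccc5)c(OCc5ccccc5)c2)[C@H](OCc5ccccc5)C3)c2c(OCc5ccccc5)cc(OCc5ccccc5)c([C@H]3c4c(OCc5ccccc5)cc(OCc5ccccc5)cc4O[C@H](c4cc(OCc5ccccc5)c(OCc5ccccc5)c(OCc5ccccc5)c4)[C@@H]3B6OC(C)(C)C(C)(C)O6)c2O[C@@H]1c1cc(OCc5ccccc5)c(OCc5ccccc5)c(OCc5ccccc5)c1 | intermediate
20 | protected trimer with free top 3-OH | CC(C)(C)[Si](C)(C)O[C@@H]1[C@@H](c2c(OCc5ccccc5)cc(OCc5ccccc5)c3c2O[C@H](c2cc(OCc5ccccc5)c(OCc5ccccc5)c(OCc5ccccc5)c2)[C@H](OCc5ccccc5)C3)c2c(OCc5ccccc5)cc(OCc5ccccc5)c([C@H]3c4c(OCc5ccccc5)cc(OCc5ccccc5)cc4O[C@H](c4cc(OCc5ccccc5)c(OCc5ccccc5)c(OCc5ccccc5)c4)[C@@H]3O)c2O[C@@H]1c1cc(OCc5ccccc5)c(OCc5ccccc5)c(OCc5ccccc5)c1 | intermediate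
21 | top 3-O-benzyl trimer, middle 3-O-TBS | CC(C)(C)[Si](C)(C)O[C@@H]1[C@@H](c2c(OCc5ccccc5)cc(OCc5ccccc5)c3c2O[C@H](c2cc(OCc5ccccc5)c(OCc5ccccc5)c(OCc5ccccc5)c2)[C@H](OCc5ccccc5)C3)c2c(OCc5ccccc5)cc(OCc5ccccc5)c([C@H]3c4c(OCc5ccccc5)cc(OCc5ccccc5)cc4O[C@H](c4cc(OCc5ccccc5)c(OCc5ccccc5)c(OCc5ccccc5)c4)[C@@H]3OCc5ccccc5)c2O[C@@H]1c1cc(OCc5ccccc5)c(OCc5ccccc5)c(OCc5ccccc5)c1 | intermediate
22 | perbenzylated trimer with free middle 3-OH | O[C@@H]1[C@@H](c2c(OCc5ccccc5)cc(OCc5ccccc5)c3c2O[C@H](c2cc(OCc5ccccc5)c(OCc5ccccc5)c(OCc5ccccc5)c2)[C@H](OCc5ccccc5)C3)c2c(OCc5ccccc5)cc(OCc5ccccc5)c([C@H]3c4c(OCc5ccccc5)cc(OCc5ccccc5)cc4O[C@H](c4cc(OCc5ccccc5)c(OCc5ccccc5)c(OCc5ccccc5)c4)[C@@H]3OCc5ccccc5)c2O[C@@H]1c1cc(OCc5ccccc5)c(OCc5ccccc5)c(OCc5ccccc5)c1 | intermediate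
23 | 3,4,5-tris(benzyloxy)benzoyl chloride | O=C(Cl)c1cc(OCc2ccccc2)c(OCc2ccccc2)c(OCc2ccccc2)c1 | starting material
24 | perbenzylated trimer 3-O-gallate | O=C(O[C@@H]1[C@@H](c2c(OCc5ccccc5)cc(OCc5ccccc5)c3c2O[C@H](c2cc(OCc5ccccc5)c(OCc5ccccc5)c(OCc5ccccc5)c2)[C@H](OCc5ccccc5)C3)c2c(OCc5ccccc5)cc(OCc5ccccc5)c([C@H]3c4c(OCc5ccccc5)cc(OCc5ccccc5)cc4O[C@H](c4cc(OCc5ccccc5)c(OCc5ccccc5)c(OCc5ccccc5)c4)[C@@H]3OCc5ccccc5)c2O[C@@H]1c1cc(OCc5ccccc5)c(OCc5ccccc5)c(OCc5ccccc5)c1)c1cc(OCc5ccccc5)c(OCc5ccccc5)c(OCc5ccccc5)c1 | intermediate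
25 | CNP0278699.1 | O=C(O[C@@H]1[C@@H](c2c(O)cc(O)c3c2O[C@H](c2cc(O)c(O)c(O)c2)[C@H](O)C3)c2c(O)cc(O)c([C@H]3c4c(O)cc(O)cc4O[C@H](c4cc(O)c(O)c(O)c4)[C@@H]3O)c2O[C@@H]1c1cc(O)c(O)c(O)c1)c1cc(O)c(O)c(O)c1 | target

**Step count**

Total: 18 steps. Longest linear sequence: 13 steps (steps 1, 2, 3, 4, 6, 9, 10, 13, 14, 15, 16, 17, 18).

**Steps most likely to fail**

1. Step 13 (Proposed new method). The quinone methide or its protonated form may be intercepted by the electron-rich A rings of another molecule (Friedel–Crafts oligomerisation), may lose boron after the first bond is formed (alkenyl transfer in place of ring closure), or may add with poor facial or endo/exo selectivity. The fallback is the known flavan-4-yl cation coupling. It sets out from 7 (and uses 6) and comes back to the route at 21. Bromine–lithium exchange on 7 (t-BuLi, THF, −78 °C) and quench with methanol should give the debrominated dimer F1. Oxidation of 6 with DDQ in the presence of 2-ethoxyethanol should give 4β-(2-ethoxyethoxy)-hexa-O-benzyl-epigallocatechin F2. TMSOTf-catalysed coupling of F2 with an excess of F1 (CH2Cl2, −78 °C) should bond top C4 to C8 of the middle unit anti to the C3 benzyloxy group and so deliver 21 directly.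

2. Step 9. Addition of the hindered 2,6-dioxygenated aryllithium to the hindered, electron-rich aldehyde may be slower than proton transfer from benzylic ether positions, so that the aryllithium is quenched before C–C bond formation. The fallback reverses the polarity. It sets out from 7 and comes back at 13. The aryllithium 11 is trapped with the small electrophile DMF to give the 8-formyl dimer F3. F3 is then treated with the bromomagnesium phenoxide of commercial 3,5-bis(benzyloxy)phenol (Oc1cc(OCc2ccccc2)cc(OCc2ccccc2)c1, deprotonated with EtMgBr in toluene/CH2Cl2, rt). This chelation-directed ortho-hydroxyalkylation of a magnesium phenoxide by an aryl aldehyde should give 13 without the allyl detour.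

3. Step 15. O-Alkylation of the axial top 3-OH, flanked by aryl-bearing C2 and C4, may stall, and forcing the alkoxide may degrade the material. The fallback lets boron serve as the mask for top O3, so no benzylation is needed. It sets out from 19 and comes back at 25. TBAF in THF should give the desilylated boronate F4. Acylation with 23 (Et3N, DMAP, CH2Cl2) should give the galloylated boronate F5. Oxidation with NaBO3·4H2O in THF/H2O at rt should give the perbenzylated trimer gallate with free top 3-OH F6. Hydrogenolysis (H2, Pd(OH)2/C) should then give 25.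

**Further compounds**

F1 | step 13 | debrominated middle–bottom dimer (C8–H on the middle unit) | CC(C)(C)[Si](C)(C)O[C@@H]1[C@@H](c2c(OCc5ccccc5)cc(OCc5ccccc5)c3c2O[C@H](c2cc(OCc5ccccc5)c(OCc5ccccc5)c(OCc5ccccc5)c2)[C@H](OCc5ccccc5)C3)c2c(OCc5ccccc5)cc(OCc5ccccc5)cc2O[C@@H]1c1cc(OCc5ccccc5)c(OCc5ccccc5)c(OCc5ccccc5)c1
F2 | step 13 | 4β-(2-ethoxyethoxy)-hexa-O-benzyl-epigallocatechin | c1ccccc1CO[C@@H]1[C@@H](OCCOCC)c2c(OCc3ccccc3)cc(OCc3ccccc3)cc2O[C@@H]1c1cc(OCc2ccccc2)c(OCc2ccccc2)c(OCc2ccccc2)c1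
F3 | step 9 | 8-formyl middle–bottom dimer | CC(C)(C)[Si](C)(C)O[C@@H]1[C@@H](c2c(OCc5ccccc5)cc(OCc5ccccc5)c3c2O[C@H](c2cc(OCc5ccccc5)c(OCc5ccccc5)c(OCc5ccccc5)c2)[C@H](OCc5ccccc5)C3)c2c(OCc5ccccc5)cc(OCc5ccccc5)c(C=O)c2O[C@@H]1c1cc(OCc5ccccc5)c(OCc5ccccc5)c(OCc5ccccc5)c1
F4 | step 15 | desilylated C3-boryl trimer (middle 3-OH free) | O[C@@H]1[C@@H](c2c(OCc5ccccc5)cc(OCc5ccccc5)c3c2O[C@H](c2cc(OCc5ccccc5)c(OCc5ccccc5)c(OCc5ccccc5)c2)[C@H](OCc5ccccc5)C3)c2c(OCc5ccccc5)cc(OCc5ccccc5)c([C@H]3c4c(OCc5ccccc5)cc(OCc5ccccc5)cc4O[C@H](c4cc(OCc5ccccc5)c(OCc5ccccc5)c(OCc5ccccc5)c4)[C@@H]3B6OC(C)(C)C(C)(C)O6)c2O[C@@H]1c1cc(OCc5ccccc5)c(OCc5ccccc5)c(OCc5ccccc5)c1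
F5 | step 15 | galloylated C3-boryl trimer | O=C(O[C@@H]1[C@@H](c2c(OCc5ccccc5)cc(OCc5ccccc5)c3c2O[C@H](c2cc(OCc5ccccc5)c(OCc5ccccc5)c(OCc5ccccc5)c2)[C@H](OCc5ccccc5)C3)c2c(OCc5ccccc5)cc(OCc5ccccc5)c([C@H]3c4c(OCc5ccccc5)cc(OCc5ccccc5)cc4O[C@H](c4cc(OCc5ccccc5)c(OCc5ccccc5)c(OCc5ccccc5)c4)[C@@H]3B6OC(C)(C)C(C)(C)O6)c2O[C@@H]1c1cc(OCc5ccccc5)c(OCc5ccccc5)c(OCc5ccccc5)c1)c1cc(OCc5ccccc5)c(OCc5ccccc5)c(OCc5ccccc5)c1
F6 | step 15 | perbenzylated trimer gallate with free top 3-OH | O=C(O[C@@H]1[C@@H](c2c(OCc5ccccc5)cc(OCc5ccccc5)c3c2O[C@H](c2cc(OCc5ccccc5)c(OCc5ccccc5)c(OCc5ccccc5)c2)[C@H](OCc5ccccc5)C3)c2c(OCc5ccccc5)cc(OCc5ccccc5)c([C@H]3c4c(OCc5ccccc5)cc(OCc5ccccc5)cc4O[C@H](c4cc(OCc5ccccc5)c(OCc5ccccc5)c(OCc5ccccc5)c4)[C@@H]3O)c2O[C@@H]1c1cc(OCc5ccccc5)c(OCc5ccccc5)c(OCc5ccccc5)c1)c1cc(OCc5ccccc5)c(OCc5ccccc5)c(OCc5ccccc5)c1
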